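**Plan**
Auranetin is 3,6,7,8,4'-pentamethoxyflavone, made up of ring A (trimethoxybenzo), ring C (pyranone) and ring B (anisyl). It has no stereocentre and no stereogenic double bond, so no stereochemistry has to be introduced.
Retrosynthesis: the O–CH3 bond and then the C3–O bond at C3 are removed, leading back to the 3-unsubstituted flavone. Ring C is then cut at C4a–C4, C4–C3 and O1–C2.
Enabling feature: in ring C the carbonyl carbon C4 is a single carbon held between C4a of ring A, whose neighbour C8a carries O1, and the C3=C2 pair that bears ring B. C4 therefore maps onto carbon monoxide, C3–C2–ring B onto a terminal arylalkyne, and C4a/C8a–O1 onto an ortho-iodophenol.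
Forward: ring A is bought with all four oxygens in place and is iodinated next to its free hydroxyl. One palladium-catalysed three-component operation then closes ring C and attaches ring B. C3 is finally hydroxylated through a transient epoxide and methylated.

Key step: step 2

Remark: dimethyldioxirane is not a catalogue item. It is taken as a reagent solution, distilled beforehand from acetone, NaHCO3 and the triple salt 2KHSO5·KHSO4·K2SO4, and lies outside the step count.

**Step 1**
Reactants: 1 2,3,4-trimethoxyphenol
Product: 2 6-iodo-2,3,4-trimethoxyphenol
Conditions: I2 (1.0 equiv), NaHCO3, THF–H2O, 0 °C to rt, under N2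
Reagents that add atoms: iodine, [I][I]
Why: Electrophilic aromatic iodination under mildly basic conditions runs through the phenoxide, whose para carbon and one ortho carbon already carry methoxy groups, so iodine should enter at the only free ortho carbon C6 (also para to the 3-methoxy group) rather than at C5, which is meta to the oxygen anion; no stereocentre is formed.

**Step 2**
Reactants: 2 6-iodo-2,3,4-trimethoxyphenol; 3 4-ethynylanisole; 4 carbon monoxide
Product: 7 6,7,8-trimethoxy-2-(4-methoxyphenyl)-4H-chromen-4-one, via ortho-hydroxyaryl ynone 5 (not isolated), via diethylamino enaminone 6 (not isolated)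
Conditions: PdCl2(dppf) (5 mol %), 3 (1.3 equiv), CO (20 bar), Et2NH (solvent), 120 °C, autoclave
Reagents that add atoms: carbon monoxide (compound 4), [C-]#[O+]; diethylamine, CCNCC (held only in intermediate 6, released again on ring closure)
Why: In situ reduction of PdCl2(dppf) gives zerovalent palladium, which adds oxidatively to the C–I bond of 2; CO insertion gives the aroylpalladium iodide, and amine-assisted transfer of the acetylide of 3 followed by reductive elimination forms C4a–C4 and C4–C3 in ynone 5. Diethylamine then adds in conjugate fashion to 5 to give enaminone 6, and the phenol oxygen attacks the amine-bearing carbon and expels diethylamine, forming O1–C2. The closest known reaction type is the copper-free carbonylative Sonogashira coupling–cyclisation of ortho-iodophenols with terminal arylacetylenes in a secondary amine, an established flavone synthesis. Ring C closes in a 6-endo mode (6-endo-trig addition–elimination on the enaminone), and no stereocentre is created. Carbonylative rather than direct alkynylation is secured by the CO pressure, the absence of copper and the electron-rich aryl group, which migrates readily to CO; six- rather than five-membered closure is secured because turning the triple bond into the enaminone removes the 5-exo-dig path and leaves the amine-bearing carbon as the only electrophilic site. The sense of ring fusion is fixed by the substrate, since the iodine-bearing carbon has a single ortho hydroxyl and all other oxygens are methyl ethers.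

**Step 3**
Reactants: 7 6,7,8-trimethoxy-2-(4-methoxyphenyl)-4H-chromen-4-one
Product: 9 3-hydroxy-6,7,8-trimethoxy-2-(4-methoxyphenyl)-4H-chromen-4-one, via racemic 2,3-epoxyflavanone 8 (not isolated)
Conditions: dimethyldioxirane (ca. 0.08 M in acetone, excess, in portions), CH2Cl2, 0 °C to rt; then p-TsOH·H2O (cat.), CH2Cl2, rt
Reagents that add atoms: dimethyldioxirane, CC1(C)OO1
Why: Dioxirane epoxidation of the C2=C3 enol-ether bond of a flavone, a known entry to flavonols, should give the racemic and necessarily cis-fused epoxide 8, which acid opens at C2 (cation stabilised by O1 and the anisyl ring) and which then loses H3 to restore the aromatic pyranone, erasing both transient stereocentres.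

**Step 4**
Reactants: 9 3-hydroxy-6,7,8-trimethoxy-2-(4-methoxyphenyl)-4H-chromen-4-one
Product: 10 auranetin (3,6,7,8-tetramethoxy-2-(4-methoxyphenyl)-4H-chromen-4-one)
Conditions: MeI, K2CO3, acetone, reflux
Reagents that add atoms: iodomethane, CI
Why: Williamson ether synthesis, in which the 3-hydroxyl is the only acidic site and its potassium salt is methylated by SN2 attack on iodomethane; no stereocentre is involved.

**Compound list**
1 | 2,3,4-trimethoxyphenol | COc1ccc(O)c(OC)c1OC | starting material
2 | 6-iodo-2,3,4-trimethoxyphenol | COc1cc(I)c(O)c(OC)c1OC | intermediate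
3 | 4-ethynylanisole (1-ethynyl-4-methoxybenzene) | COc1ccc(C#C)cc1 | starting material
4 | carbon monoxide | [C-]#[O+] | starting material
5 | 1-(2-hydroxy-3,4,5-trimethoxyphenyl)-3-(4-methoxyphenyl)prop-2-yn-1-one | COc1ccc(C#CC(=O)c2cc(OC)c(OC)c(OC)c2O)cc1 | intermediate (not isolated)
6 | (E)-3-(diethylamino)-1-(2-hydroxy-3,4,5-trimethoxyphenyl)-3-(4-methoxyphenyl)prop-2-en-1-one (push–pull alkene, geometry mobile, written as E) | CCN(CC)/C(=C/C(=O)c1cc(OC)c(OC)c(OC)c1O)c1ccc(OC)cc1 | intermediate (not isolated)
7 | 6,7,8-trimethoxy-2-(4-methoxyphenyl)-4H-chromen-4-one | COc1ccc(-c2cc(=O)c3cc(OC)c(OC)c(OC)c3o2)cc1 | intermediate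
8 | rac-2,3-epoxy-6,7,8-trimethoxy-2-(4-methoxyphenyl)chroman-4-one (cis ring fusion; one enantiomer of the racemate written) | COc1ccc(cc1)[C@@]12O[C@@H]1C(=O)c1cc(OC)c(OC)c(OC)c1O2 | intermediate (not isolated)
9 | 3-hydroxy-6,7,8-trimethoxy-2-(4-methoxyphenyl)-4H-chromen-4-one | COc1ccc(-c2oc3c(OC)c(OC)c(OC)cc3c(=O)c2O)cc1 | intermediate
10 | auranetin, 3,6,7,8-tetramethoxy-2-(4-methoxyphenyl)-4H-chromen-4-one | COc1ccc(-c2oc3c(OC)c(OC)c(OC)cc3c(=O)c2OC)cc1 | target

**Totals**
Total step count: 4.
Longest linear sequence: 4 steps (1 → 2 → 7 → 9 → 10).

**Steps most likely to fail**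

Step 2. Several processes could compete with the intended sequence:
- CO insertion may be outrun by direct alkynylation.
- The aroylpalladium species may be captured by diethylamine instead of the alkyne.
- Five-membered closure may compete with six-membered closure.
- Reductive loss of iodine may consume the aryl iodide.

The fallback gives up the carbonylation and builds ring C by classical chalcone chemistry. It sets out from 1 and comes back to the route at 7. Ortho-acylation of 1 with acetic acid and BF3·OEt2 at about 85 °C (Friedel–Crafts acylation, Fries-type ortho delivery) should give 1-(2-hydroxy-3,4,5-trimethoxyphenyl)ethan-1-one F1. Claisen–Schmidt condensation of this ketone with 4-methoxybenzaldehyde (KOH, EtOH, rt) should give (E)-1-(2-hydroxy-3,4,5-trimethoxyphenyl)-3-(4-methoxyphenyl)prop-2-en-1-one F2. Oxidative cyclisation with catalytic I2 in DMSO at 130 °C should then deliver 7.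

Step 1. Three processes could spoil the iodination:
- Iodination may occur at C5 under the influence of the methoxy groups.
- A second iodination may follow the first.
- The electron-rich para-methoxyphenol may undergo oxidative demethylation.

The fallback replaces electrophilic substitution by directed ortho-metalation. It sets out from 1 and comes back at 2. Protection with chloromethyl methyl ether and iPr2NEt in CH2Cl2 should give 1,2,3-trimethoxy-4-(methoxymethoxy)benzene F3. Treatment with n-BuLi and TMEDA in THF (−78 to 0 °C) should deprotonate next to the acetal oxygen, the stronger director, to give [3,4,5-trimethoxy-2-(methoxymethoxy)phenyl]lithium F4. Quenching with I2 should give 1-iodo-3,4,5-trimethoxy-2-(methoxymethoxy)benzene F5. HCl in MeOH at rt then releases 2.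

Step 3. Oxygen transfer to the carbonyl-conjugated C2=C3 bond may be sluggish. Long exposure may bring on oxidation of the electron-rich rings or fragmentation of the epoxide before it isomerises. The fallback reverses the polarity and makes C3 the nucleophile. It sets out from 7 and comes back at 9. Deprotonation with LiN(iPr)2 in THF at −78 °C should give 3-lithio-6,7,8-trimethoxy-2-(4-methoxyphenyl)-4H-chromen-4-one F6. Trapping with B(OMe)3 should give dimethyl [6,7,8-trimethoxy-2-(4-methoxyphenyl)-4-oxo-4H-chromen-3-yl]boronate F7. Oxidation with H2O2 and AcOH (0 °C to rt) then converts the C–B bond into the C3–OH of 9.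

**Further compounds**
F1 | step 2 | 1-(2-hydroxy-3,4,5-trimethoxyphenyl)ethan-1-one | CC(=O)c1cc(OC)c(OC)c(OC)c1O
F2 | step 2 | (E)-1-(2-hydroxy-3,4,5-trimethoxyphenyl)-3-(4-methoxyphenyl)prop-2-en-1-one | COc1ccc(/C=C/C(=O)c2cc(OC)c(OC)c(OC)c2O)cc1
F3 | step 1 | 1,2,3-trimethoxy-4-(methoxymethoxy)benzene | COCOc1ccc(OC)c(OC)c1OC
F4 | step 1 | [3,4,5-trimethoxy-2-(methoxymethoxy)phenyl]lithium | [Li]c1cc(OC)c(OC)c(OC)c1OCOC
F5 | step 1 | 1-iodo-3,4,5-trimethoxy-2-(methoxymethoxy)benzene | COCOc1c(I)cc(OC)c(OC)c1OC
F6 | step 3 | 3-lithio-6,7,8-trimethoxy-2-(4-methoxyphenyl)-4H-chromen-4-one | [Li]c1c(-c2ccc(OC)cc2)oc2c(OC)c(OC)c(OC)cc2c1=O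
F7 | step 3 | dimethyl [6,7,8-trimethoxy-2-(4-methoxyphenyl)-4-oxo-4H-chromen-3-yl]boronate | COB(OC)c1c(-c2ccc(OC)cc2)oc2c(OC)c(OC)c(OC)cc2c1=O
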